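Compound numbers are those of the steps and of the compound list below.

## Analysis of the target

Compound 11, 2,5,6-tribromo-1-methyl-1H-indole-3-carbaldehyde, is a planar indole: a benzene ring (ring A: C3a, C4, C5, C6, C7, C7a) fused to a pyrrole ring (ring B: N1, C2, C3, C3a, C7a). It has no stereocentre and no stereogenic axis, so the synthesis is a problem of regiochemistry only. Five of the seven substitutable positions are occupied: methyl on N1, bromine on C2, a formyl group on C3 and bromine on C5 and C6, which leaves hydrogen only on C4 and C7. The aldehyde excludes organometallic and hydride reagents once it is present, the C2–Br bond is the β-halide of a vinylogous formamide and can be displaced by nucleophiles through addition–elimination, and all three C–Br bonds forbid alkyllithium reagents, catalytic hydrogenation and zerovalent palladium or nickel. The difficulty is that electrophilic bromination cannot deliver this pattern: a free indole reacts first at C3, a 3-acylindole is deactivated at C2, and in ring A the 5,6-pair has to be told apart from the 4,5-, 4,6- and 6,7-pairs. The strategy rests on the fact that C3 carries a carbonyl carbon and is joined through C3–C3a to the arene carbon ortho to the nitrogen-bearing C7a, while C2 is a CH group before its bromination; this is the bond pattern that a [3,3] shift of an N-aryl O-vinyl hydroxylamine made from a propiolate ester leaves behind. Seen from C7a, the bromine on C5 is para and that on C6 is meta, so ring A maps onto a 3,4-dibromophenyl group that can be bought with both halogens in place.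

## Retrosynthetic reasoning

The formyl group of 11 is made last, because it is the function least able to survive the other operations. It is traced back through the primary alcohol 10 to the methyl ester 9. No skeletal bond is cut here; the carbon is only moved from the carboxyl to the aldehyde oxidation level. What is gained is a C3 substituent that tolerates a strong base. The forward steps need a hydride reduction that leaves three C–Br bonds alone and a mild oxidation of a benzylic-type alcohol.

In 9 the C2–Br bond is cut, which leads to the 2-lithio species 8 and from there to the C2–H compound 7. C2–H is the only C–H bond of ring B. It lies between N1 and the ester carbonyl, so it is the most acidic ring proton and the only one that the ester can direct a base to. Electrophilic substitution is not an option at this deactivated carbon. The forward reaction has to use a hindered amide base, which deprotonates but does not exchange aryl bromides, and an electrophilic bromine donor.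

The N1–CH3 bond of 7 is cut next and gives the N–H indole 6. The methyl group is introduced before the metalation so that no acidic N–H is present in that step. The vinylogous carbamate makes the N–H acidic enough for a mild methylation.

Compound 6 is disconnected at C3–C3a and N1–C2, the two bonds of ring B that join the arene part to the three-carbon part. This leads through the ortho-aminoaryl formylacetate 5 and the O-vinyl ether 4 back to the hydroxylamine 2 and methyl propiolate 3. The alkyne 3 supplies C2, C3 and the ester carbon at the right oxidation level. Compound 2 supplies ring A with both bromines, N1, and an oxygen atom that holds the two partners together until the N–O bond is spent in the rearrangement. Cutting here and not in ring A keeps both aryl bromines in a purchased arene and builds ring B already aromatic, with two skeletal bonds formed in one operation. The forward reaction has to achieve O- rather than N-addition of 2 to the alkyne, and bond formation at the ortho carbon that is not flanked by bromine.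

The hydroxylamine 2 is finally traced to the nitroarene 1 by adjusting the oxidation level at nitrogen. The forward step is a partial reduction that must stop two electrons short of the aniline and must not touch the bromines.

## Alternatives that were turned down

Alternative 1: Ring A is taken apart completely, at C3a–C7a, C4–C5 and C6–C7, into the ynamide diyne A1 (N-(but-3-yn-1-yl)-N-ethynyl-4-methylbenzenesulfonamide) and the alkyne A2 (bis(trimethylsilyl)acetylene). In the forward direction CpCo(CO)2 (monovalent cobalt) would mediate a [2+2+2] cocyclisation to the indoline A3 (1-(4-methylbenzenesulfonyl)-5,6-bis(trimethylsilyl)indoline), and ipso-bromodesilylation would later turn the two silyl groups into the two bromines.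
- For it: the two silyl groups end up on C5 and C6 by connectivity alone, so no isomer question arises in ring A. On this point it is stronger than the chosen route, which relies on a steric bias.
- Against it: A3 is an N-sulfonyl indoline with nothing on C2 and C3. Dehydrogenation to the indole, removal of the sulfonyl group, N-methylation, C3 formylation and C2 bromination would all still be needed, and the last would lack a directing ester. A1 is a terminal ynamide that takes several steps to make, and the double bromodesilylation of two neighbouring silyl groups has to outrun protodesilylation.
- Comparison: the count would run well beyond ten steps against six. The chosen strategy delivers ring B aromatic, with the C3 carbon attached, from purchasable materials.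

Alternative 2: Ring A is cut at C7–C7a and C3a–C4, which leads back to A5 (1-methylpyrrole) and A4 (3,4-dibromo-2,5-dimethoxytetrahydrofuran, the cyclic bis-acetal of a 2,3-dibrominated 1,4-dialdehyde). In the forward direction acid would unmask the dialdehyde, which would alkylate C2 and then C3 of A5; two dehydrations would aromatise the new ring to A6 (5,6-dibromo-1-methyl-1H-indole).
- For it: it is the shortest route on paper. The N-methyl group and both bromines are in place after one step, and the symmetric electrophile leaves no doubt about the 5,6-pattern. In step count and in ring A regiochemistry it is stronger than the chosen strategy.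
- Against it: both α-positions of a pyrrole are more nucleophilic than its β-positions, so bridging of two pyrrole units and oligomerisation compete with closure at C3. The α-bromo aldehyde units can lose hydrogen bromide under the acidic conditions, which would cost one of the bromines. A6 also has no carbon on C3 and no handle on C2: formylation at C3 by a Vilsmeier–Haack reaction is easy, but the C2 bromination of the resulting 3-formylindole has neither an activating nor a directing group and cannot be done with a strong base in the presence of the aldehyde.
- Comparison: the chosen strategy is longer, but it brings the C3 carbonyl with it and uses it as the director for the C2 metalation, so every step addresses a position that is activated for it.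

Alternative 3: Ring B is cut at N1–C7a and C3–C3a, which leads back to the aryne precursor A7 (4,5-dibromo-2-(trimethylsilyl)phenyl trifluoromethanesulfonate) and the amino ketone A8 (N-(3,3-dimethoxy-2-oxopropyl)-4-methylbenzenesulfonamide). In the forward direction fluoride would release the symmetric aryne from A7, the sulfonamide nitrogen would add to it and the resulting aryl anion would close onto the ketone to give the racemic 3-hydroxyindoline A9 (5,6-dibromo-3-(dimethoxymethyl)-1-(4-methylbenzenesulfonyl)indolin-3-ol). Its single stereocentre would disappear on dehydration.
- For it: the aryne is symmetric, so the regiochemical question of the chosen key step does not exist, and the formyl carbon arrives as an acetal at the aldehyde oxidation level, which saves the reduction and oxidation. On both points it is stronger.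
- Against it: A7 is not a simple purchase, and its preparation requires a silylation that distinguishes between several C–Br bonds. A8 is an enolisable α-amino ketone. Protonation of the aryl anion competes with its addition to the ketone. After A9 the route still needs dehydration, C2 bromination, removal of the sulfonyl group, N-methylation and acetal hydrolysis.
- Comparison: the exchange of sulfonyl for methyl alone costs two steps, and the total comes to about ten. The chosen strategy reaches an N–H indole that is methylated directly, in six steps from commercial materials.

Key step: step 2

Remark: the target has no stereocentre; intermediate 5 has one enolisable, configurationally labile centre that is lost on aromatisation and is drawn without a descriptor.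

## Route

Step 1
Reactants: 1 1,2-dibromo-4-nitrobenzene
Product: 2 N-(3,4-dibromophenyl)hydroxylamine
Conditions: N2H4·H2O, Rh/C (cat.), THF, 0 °C to rt
Reagents that add atoms: none
Why: Catalytic transfer hydrogenation of a nitroarene with hydrazine on rhodium stops at the hydroxylamine at or below room temperature, because N–O hydrogenolysis is slow on this metal (partial nitro reduction); aryl bromides are tolerated under these mild conditions. Compound 2 is not stored but taken into step 2 at once.

Step 2
Reactants: 2 N-(3,4-dibromophenyl)hydroxylamine; 3 methyl propiolate
Product: 6 methyl 5,6-dibromo-1H-indole-3-carboxylate, via O-vinyl hydroxylamine 4 (not isolated), via aminoaryl formylacetate 5 (not isolated)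
Conditions: DABCO (10 mol %), THF, 0 °C to rt
Reagents that add atoms: none
Why: DABCO adds to alkyne 3 and the resulting zwitterion deprotonates the O–H of 2; the hydroxylamine oxygen then adds to the activated alkene and the amine is expelled, which gives the E-configured O-vinyl ether 4 (amine-catalysed oxa-Michael addition–elimination). The weak N–O bond of 4 breaks in a [3,3] sigmatropic shift, the hydroxylamine counterpart of the C–C bond-forming step of the Fischer indole synthesis, in which the free ortho carbon bonds to the carbon alpha to the ester and so forms C3–C3a; tautomerisation restores the arene and leaves the ortho-aminoaryl formylacetate 5. Ring B closes when the aniline nitrogen attacks the aldehyde carbon in a 5-exo-trig mode and the adduct dehydrates, which forms N1–C2 and the aromatic pyrrole. The closest known reaction type is the amine-catalysed annulation of N-arylhydroxylamines with electron-poor terminal alkynes to N–H indoles that carry a carbonyl group on C3. No stereocentre is created that persists, since the only sp3 centre of 5 is lost on aromatisation. Chemoselectivity for O- over N-addition comes from the nucleophilic catalyst, which turns the more acidic O–H into the reacting anion. The regioselectivity needed is bonding at the ortho carbon para to the meta bromine: the other ortho carbon lies between nitrogen and a bromine that is pushed towards it by its bromine neighbour, so the chair-like transition state there is hindered and the 5,6-dibromo indole should predominate over the 4,5-isomer. Only a slight excess of 3 is used so that the N–H of 6 is not vinylated in turn.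

Step 3
Reactants: 6 methyl 5,6-dibromo-1H-indole-3-carboxylate
Product: 7 methyl 5,6-dibromo-1-methyl-1H-indole-3-carboxylate
Conditions: MeI, K2CO3, DMF, rt
Reagents that add atoms: iodomethane, CI
Why: The N–H of a 3-alkoxycarbonylindole is acidified by the vinylogous carbamate, so carbonate is enough to form the indolyl anion, which iodomethane alkylates on nitrogen (SN2 N-alkylation); C3 is blocked, and the ester and the aryl bromides are inert.

Step 4
Reactants: 7 methyl 5,6-dibromo-1-methyl-1H-indole-3-carboxylate
Product: 9 methyl 2,5,6-tribromo-1-methyl-1H-indole-3-carboxylate, via 2-lithioindole ester 8 (not isolated)
Conditions: LiN(i-Pr)2 (LDA, commercial solution), THF, −78 °C; then BrCl2C–CCl2Br, −78 °C to rt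
Reagents that add atoms: 1,2-dibromo-1,1,2,2-tetrachloroethane, BrC(Cl)(Cl)C(Cl)(Cl)Br
Why: C2–H is the most acidic ring proton, alpha to N1 and ortho to the ester carbonyl that coordinates lithium, and a lithium dialkylamide deprotonates it without bromine–lithium exchange (ester-directed ortho metalation); the 2-lithio species 8 then takes bromine from the dibromide, which fragments to tetrachloroethene and bromide. A short metalation time at −78 °C keeps 8 from attacking the weakly electrophilic vinylogous carbamate ester of a second molecule.

Step 5
Reactants: 9 methyl 2,5,6-tribromo-1-methyl-1H-indole-3-carboxylate
Product: 10 (2,5,6-tribromo-1-methyl-1H-indol-3-yl)methanol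
Conditions: i-Bu2AlH (DIBAL-H), CH2Cl2, −78 to 0 °C; aq. potassium sodium tartrate
Reagents that add atoms: none
Why: The electrophilic aluminium hydride reduces the ester through the aldehyde to the alkoxide of the primary alcohol (hydride reduction of an ester) and does not attack aryl or C2 bromides at low temperature. The neutral tartrate work-up avoids acid, which would ionise the indol-3-ylmethanol; crude 10 is used directly.

Step 6
Reactants: 10 (2,5,6-tribromo-1-methyl-1H-indol-3-yl)methanol
Product: 11 2,5,6-tribromo-1-methyl-1H-indole-3-carbaldehyde
Conditions: MnO2 (activated, excess), CH2Cl2, rt
Reagents that add atoms: none
Why: Activated MnO2 oxidises benzylic-type carbinols selectively to aldehydes under neutral heterogeneous conditions (benzylic alcohol oxidation); the product is a vinylogous formamide that is not oxidised further, and the C2 bromide is not exposed to nucleophiles.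

## Compound list

1 | 1,2-dibromo-4-nitrobenzene | O=[N+]([O-])c1ccc(Br)c(Br)c1 | starting material
2 | N-(3,4-dibromophenyl)hydroxylamine | ONc1ccc(Br)c(Br)c1 | intermediate
3 | methyl propiolate | C#CC(=O)OC | starting material
4 | methyl (E)-3-{[(3,4-dibromophenyl)amino]oxy}prop-2-enoate | COC(=O)/C=C/ONc1ccc(Br)c(Br)c1 | intermediate (not isolated)
5 | methyl 2-(2-amino-4,5-dibromophenyl)-3-oxopropanoate (racemic, configurationally labile) | COC(=O)C(C=O)c1cc(Br)c(Br)cc1N | intermediate (not isolated)
6 | methyl 5,6-dibromo-1H-indole-3-carboxylate | COC(=O)c1c[nH]c2cc(Br)c(Br)cc12 | intermediate
7 | methyl 5,6-dibromo-1-methyl-1H-indole-3-carboxylate | COC(=O)c1cn(C)c2cc(Br)c(Br)cc12 | intermediate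
8 | methyl 5,6-dibromo-2-lithio-1-methyl-1H-indole-3-carboxylate | [Li]c1c(C(=O)OC)c2cc(Br)c(Br)cc2n1C | intermediate (not isolated)
9 | methyl 2,5,6-tribromo-1-methyl-1H-indole-3-carboxylate | COC(=O)c1c(Br)n(C)c2cc(Br)c(Br)cc12 | intermediate
10 | (2,5,6-tribromo-1-methyl-1H-indol-3-yl)methanol | OCc1c(Br)n(C)c2cc(Br)c(Br)cc12 | intermediate
11 | 2,5,6-tribromo-1-methyl-1H-indole-3-carbaldehyde | Cn1c(Br)c(C=O)c2cc(Br)c(Br)cc21 | target

## Step count and least certain steps

Total step count: 6. Longest linear sequence: 6 steps, from 1 to 11; compound 3 enters in step 2.

Step 2 (key step). The most likely failure is poor site selectivity in the [3,3] shift. Bonding at the ortho carbon between nitrogen and bromine would place the bromines on C4 and C5, and a meta halogen gives only a steric preference, not an electronic one. N-addition of 2 to the alkyne and base-induced self-condensation of 2 to an azoxyarene would lower the throughput further. The fallback sets out from 3 and moves the bromines to a later stage. Compound 3 is reacted under the same amine catalysis with commercial N-phenylhydroxylamine (ONc1ccccc1), whose two ortho carbons are equivalent, to give methyl 1H-indole-3-carboxylate F1. F1 is then treated with Br2 in acetic acid. The C3 ester deactivates ring B, so electrophilic substitution takes place in ring A at C6 and C5, and either monobromide leads on to the same 5,6-dibromide. That product is 6, where the route is rejoined.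

Step 4. The most likely failure is competing deprotonation of ring A next to a bromine (C4–H or C7–H), after which loss of lithium bromide to an aryne or migration of bromine would scramble the halogen pattern. Attack of 8 on the ester of unreacted 7 is the second risk. The fallback uses no carbanion and sets out from 7. Saponification (NaOH, aqueous MeOH, reflux, then acidification) gives 5,6-dibromo-1-methyl-1H-indole-3-carboxylic acid F2. Pyridinium tribromide in wet tert-butanol brominates F2 at C3 with loss of carbon dioxide and carries on through further bromination and hydration at C2 to 3,3,5,6-tetrabromo-1-methylindolin-2-one F3. Zn in acetic acid removes the two C3 bromines and leaves the aryl bromides, which gives 5,6-dibromo-1-methylindolin-2-one F4. A Vilsmeier–Haack bromoformylation (POBr3, DMF, CHCl3, reflux, then water) converts the lactam carbonyl into the C2 bromide and places the formyl group on C3. This gives 11 directly, so the fallback replaces steps 4 to 6 and returns to the route at 11.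

Step 5. The most likely failure is ionisation of the C3 carbinol, or of its aluminium alkoxide, to a 3-methyleneindoleninium ion. That leads to hydrogenolysis to the 3-methyl compound in the flask, or to self-condensation during work-up or on silica. Sluggish reduction of the vinylogous carbamate ester is a lesser concern. The fallback sets out from 9 and avoids the carbinol. Aminolysis with MeNH(OMe)·HCl and AlMe3 (CH2Cl2, 0 to 40 °C) gives the Weinreb amide 2,5,6-tribromo-N-methoxy-N,1-dimethyl-1H-indole-3-carboxamide F5. Reduction with i-Bu2AlH in THF at −78 °C gives a chelated tetrahedral adduct that collapses to the aldehyde only on work-up. The route is rejoined at 11, and steps 5 and 6 are replaced.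

Step 1. The most likely failure is reduction that overshoots: N–O hydrogenolysis to the aniline, some loss of bromine on the metal surface, and condensation of 2 with partly reduced material to an azoxyarene. Compound 2 also disproportionates on standing. The fallback sets out from 1 and passes through defined oxidation levels instead of stopping a reduction half-way. Fe and NH4Cl in aqueous ethanol at reflux reduce the nitro group completely to 3,4-dibromoaniline F6. KHSO5 (used as its commercial triple salt) in CH2Cl2–water oxidises F6 to 1,2-dibromo-4-nitrosobenzene F7. Slow addition of F7 to ascorbic acid in aqueous THF at 0 °C reduces it by two electrons to 2, where the route is rejoined.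

## Further compounds

F1 | step 2 | methyl 1H-indole-3-carboxylate | COC(=O)c1c[nH]c2ccccc12
F2 | step 4 | 5,6-dibromo-1-methyl-1H-indole-3-carboxylic acid | Cn1cc(C(=O)O)c2cc(Br)c(Br)cc21
F3 | step 4 | 3,3,5,6-tetrabromo-1-methylindolin-2-one | CN1C(=O)C(Br)(Br)c2cc(Br)c(Br)cc21
F4 | step 4 | 5,6-dibromo-1-methylindolin-2-one | CN1C(=O)Cc2cc(Br)c(Br)cc21
F5 | step 5 | 2,5,6-tribromo-N-methoxy-N,1-dimethyl-1H-indole-3-carboxamide | CON(C)C(=O)c1c(Br)n(C)c2cc(Br)c(Br)cc12
F6 | step 1 | 3,4-dibromoaniline | Nc1ccc(Br)c(Br)c1
F7 | step 1 | 1,2-dibromo-4-nitrosobenzene | O=Nc1ccc(Br)c(Br)c1
A1 | alternative 1 | N-(but-3-yn-1-yl)-N-ethynyl-4-methylbenzenesulfonamide | C#CCCN(C#C)S(=O)(=O)c1ccc(C)cc1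
A2 | alternative 1 | bis(trimethylsilyl)acetylene | C[Si](C)(C)C#C[Si](C)(C)C
A3 | alternative 1 | 1-(4-methylbenzenesulfonyl)-5,6-bis(trimethylsilyl)indoline | C[Si](C)(C)c1cc2c(cc1[Si](C)(C)C)N(S(=O)(=O)c1ccc(C)cc1)CC2
A4 | alternative 2 | 3,4-dibromo-2,5-dimethoxytetrahydrofuran (mixture of stereoisomers) | COC1OC(OC)C(Br)C1Br
A5 | alternative 2 | 1-methylpyrrole | Cn1cccc1
A6 | alternative 2 | 5,6-dibromo-1-methyl-1H-indole | Cn1ccc2cc(Br)c(Br)cc21
A7 | alternative 3 | 4,5-dibromo-2-(trimethylsilyl)phenyl trifluoromethanesulfonate | C[Si](C)(C)c1cc(Br)c(Br)cc1OS(=O)(=O)C(F)(F)F
A8 | alternative 3 | N-(3,3-dimethoxy-2-oxopropyl)-4-methylbenzenesulfonamide | COC(OC)C(=O)CNS(=O)(=O)c1ccc(C)cc1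
A9 | alternative 3 | 5,6-dibromo-3-(dimethoxymethyl)-1-(4-methylbenzenesulfonyl)indolin-3-ol (racemic) | COC(OC)C1(O)CN(S(=O)(=O)c2ccc(C)cc2)c2cc(Br)c(Br)cc21
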